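**Strategy.** The plan rests on cutting the C11–C12 bond of ring C (C8, C9, C11, C12, C13, C14): the only ring bond between two non-stereogenic methylenes, each hanging on a quaternary carbon (C9 of ring B, C13 of ring D). The 11,12-seco compound already holds rings A, B, D, E, the dioxane and the guaiane; it carries a C9–CH2CO2H arm and a C13 aldehyde. As O-acyl thiohydroxamate and N-aziridinylimine, one radical chain expels CO2, joins C11 to C12, sheds styrene and N2 and caps C12 with hydrogen, giving the target directly. The trans ring-fusion centres C8, C9, C13 and C14 are built earlier and stay untouched.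

Key step: step 33

Assumption: atoms carry friedelane numbers (triterpenoid part) and primed guaiane numbers (sesquiterpene part). The cycloaddition in step 31 is taken to give both facial adducts, and the adduct that leads to the target (oxygens cis to the C10′ methyl, the more hindered face by simple steric analysis) is taken to be separable.

## Sesquiterpene diene (steps 1–7)

Step 1
Reactants: 1 (S)-carvone
Product: 2 (2R,5S)-2-methyl-5-(prop-1-en-2-yl)cyclohexan-1-one (cis-dihydrocarvone)
Conditions: ene-reductase (old-yellow-enzyme type), NADP+ (cat.), alcohol dehydrogenase, i-PrOH, phosphate buffer pH 7, 30 °C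
Reagents that add atoms: none
Why: Ene-reductase conjugate reduction of the enone C=C should deliver the α-hydrogen under enzyme control, giving the 2R centre and hence the cis relation of methyl and isopropenyl that becomes C10′/C7′.

Step 2
Reactants: 2 cis-dihydrocarvone
Product: 3 ethyl (3R,6S)-3-methyl-2-oxo-6-(prop-1-en-2-yl)cycloheptane-1-carboxylate
Conditions: N2CHCO2Et, BF3·OEt2, Et2O, 0 °C
Reagents that add atoms: ethyl diazoacetate [N-]=[N+]=CC(=O)OCC
Why: Lewis-acid-promoted diazoacetate ring expansion should proceed by migration of the less substituted α-carbon, inserting the ester-bearing carbon (C5′) on the CH2 side and leaving both stereocentres untouched at low temperature.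

Step 3
Reactants: 3 ring-expanded β-keto ester
Product: 4 ethyl (3R,6S)-3-methyl-6-(prop-1-en-2-yl)-2-(trifluoromethylsulfonyloxy)cyclohept-1-ene-1-carboxylate
Conditions: NaH, PhNTf2, THF, 0 °C to rt
Reagents that add atoms: N-phenyl-bis(trifluoromethanesulfonimide) O=S(=O)(N(c1ccccc1)S(=O)(=O)C(F)(F)F)C(F)(F)F
Why: O-triflation of the stabilised β-keto ester enolate locks the C1′=C5′ double bond in conjugation with the ester.

Step 4
Reactants: 4 enol triflate
Product: 5 ethyl (3R,6S)-3-methyl-6-(prop-1-en-2-yl)cyclohept-1-ene-1-carboxylate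
Conditions: Pd(OAc)2 (cat.), PPh3, HCO2H, Bu3N, DMF, 60 °C
Reagents that add atoms: none
Why: Palladium-catalysed formate reduction of a vinyl triflate replaces OTf by H without touching the isopropenyl group.

Step 5
Reactants: 5 cycloheptene ester
Product: 7 1-[(3R,6S)-3-methyl-6-(prop-1-en-2-yl)cyclohept-1-en-1-yl]ethan-1-one, via silyl ketone 6 (not isolated)
Conditions: Me3SiCH2Li, pentane/THF, −78 °C to rt; then MeOH, rt
Reagents that add atoms: (trimethylsilyl)methyllithium [Li]C[Si](C)(C)C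
Why: Acyl substitution by the α-silyl carbanion stops at the enolised α-silyl ketone, and protodesilylation gives the methyl ketone (ester-to-methyl-ketone conversion).

Step 6
Reactants: 7 methyl ketone
Product: 8 2-[(3R,6S)-3-methyl-6-(prop-1-en-2-yl)cyclohept-1-en-1-yl]but-3-en-2-ol
Conditions: CH2=CHMgBr, THF, −78 °C
Reagents that add atoms: vinylmagnesium bromide C=C[Mg]Br
Why: 1,2-Grignard addition to the enone carbonyl gives the divinyl carbinol; its new centre is lost in the next step.

Step 7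
Reactants: 8 divinyl carbinol
Product: 9 (5S,8R)-3,8-dimethyl-5-(prop-1-en-2-yl)-1,4,5,6,7,8-hexahydroazulene (guaia-1(5),3,11-triene)
Conditions: TsOH·H2O (cat.), CH2Cl2, 0 °C, short contact; kept cold and used at once
Reagents that add atoms: none
Why: Dehydrative Nazarov-type 4π-electrocyclisation of the pentadienyl cation closes the five-membered ring (C1′–C2′), and proton loss from C1′ should give the 1(5),3-diene before 1,5-hydrogen shifts scramble it.

## Rings D/E with C8 and C12 (steps 8–19)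

Step 8
Reactants: 10 3-methylcyclohex-2-en-1-one
Product: 11 (R)-3-methyl-3-phenylcyclohexan-1-one
Conditions: PhB(OH)2, Pd(OCOCF3)2 (cat.), (S)-t-BuPyOx (cat.), NH4PF6, H2O, ClCH2CH2Cl, 60 °C
Reagents that add atoms: phenylboronic acid OB(O)c1ccccc1
Why: Palladium-catalysed asymmetric conjugate addition of an arylboronic acid sets the quaternary centre (future C20) under control of the pyridine-oxazoline ligand.

Step 9
Reactants: 11 phenyl ketone
Product: 12 (1R)-1-methyl-3-oxocyclohexane-1-carboxylic acid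
Conditions: RuCl3·xH2O (cat.), NaIO4, CCl4/MeCN/H2O, rt
Reagents that add atoms: sodium periodate [Na+].[O-]I(=O)(=O)=O
Why: Ruthenium tetroxide degradation of the phenyl ring to CO2H turns the aryl group into C29 without touching the quaternary centre.

Step 10
Reactants: 12 keto acid
Product: 13 methyl (1R)-1-methyl-3-oxocyclohexane-1-carboxylate
Conditions: MeI, K2CO3, DMF, rt
Reagents that add atoms: iodomethane CI
Why: Carboxylate O-alkylation gives the methyl ester that survives to the target.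

Step 11
Reactants: 13 keto ester
Product: 14 methyl (1R)-1,4-dimethyl-3-oxocyclohexane-1-carboxylate
Conditions: LiN(i-Pr)2, THF, −78 °C; MeI
Reagents that add atoms: iodomethane CI
Why: Kinetic enolate methylation occurs at the CH2 remote from the quaternary carbon; the new centre (future C17) is reset in the next step.

Step 12
Reactants: 14 methylated keto ester
Product: 17 methyl (1R,4R)-1,4-dimethyl-3-oxo-4-(3-oxopentyl)cyclohexane-1-carboxylate, via imine 15 (not isolated), via alkylated imine 16 (not isolated)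
Conditions: (S)-1-phenylethylamine, TsOH (cat.), PhMe, reflux (−H2O); then ethyl vinyl ketone, THF, 40 °C; then 20% aq. AcOH, rt
Reagents that add atoms: pent-1-en-3-one C=CC(=O)CC; water O
Why: Asymmetric Michael addition of the chiral imine through its more substituted secondary enamine tautomer alkylates the methyl-bearing α-carbon on the face left open by the auxiliary, setting quaternary C17 (Me28).

Step 13
Reactants: 17 diketone
Product: 18 methyl (2R,4aR)-2,4a,8-trimethyl-7-oxo-1,2,3,4,4a,5,6,7-octahydronaphthalene-2-carboxylate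
Conditions: NaOMe, MeOH, 50 °C
Reagents that add atoms: none
Why: Intramolecular aldol condensation (second stage of a Robinson annulation) closes ring D as the C14 enone with Me27 on C13.

Step 14
Reactants: 18 octalone
Product: 19 cis-fused decalone methyl (2R,4aR,8aS)-2,4a,8-trimethyl-7-oxodecahydronaphthalene-2-carboxylate
Conditions: H2 (3 atm), Pd/C, MeOH, rt
Reagents that add atoms: none
Why: Heterogeneous hydrogenation of a 4a-methyl octalone should add hydrogen cis to the angular methyl, giving the cis D/E fusion (18β-H, 17β-Me).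

Step 15
Reactants: 19 cis-decalone
Product: 21 β-keto acetal with 13α-methyl and 13β-dimethoxymethyl, via silyl enol ether 20 (not isolated)
Conditions: TMSOTf, Et3N, CH2Cl2, rt; then HC(OMe)3, TMSOTf (cat.), CH2Cl2, −78 °C
Reagents that add atoms: trimethyl orthoformate COC(OC)OC
Why: The thermodynamic tetrasubstituted silyl enol ether (towards C13) reacts in a Mukaiyama-type alkylation with the dimethoxycarbenium ion on the convex β-face of the cis-decalin, placing C12 β and Me27 α.

Step 16
Reactants: 21 β-keto acetal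
Product: 23 C14 carbaldehyde (C14 epimers) with acetal intact, via enol ether 22 (not isolated)
Conditions: MeOCH2PPh3Cl, KN(SiMe3)2, PhMe, 0 to 80 °C; then Hg(OAc)2, THF/H2O, then aq. KI
Reagents that add atoms: (methoxymethyl)triphenylphosphonium chloride COC[P+](c1ccccc1)(c1ccccc1)c1ccccc1.[Cl-]; water O
Why: Wittig methoxymethylenation and mercury-assisted enol ether hydrolysis homologate the ketone to the aldehyde (carbon C8) under conditions that should spare the neopentyl dimethyl acetal.

Step 17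
Reactants: 23 aldehyde
Product: 24 quaternary aldehyde with 14β-methyl and 14α-formyl
Conditions: KOt-Bu, THF, 0 °C; MeI
Reagents that add atoms: iodomethane CI
Why: C-methylation of the exocyclic aldehyde enolate should occur axially on the convex β-face, anti to the axial 13α-methyl, giving the trans vicinal quaternary methyls (Me26 β, Me27 α).

Step 18
Reactants: 24 quaternary aldehyde
Product: 25 (E)-enone (C14–CH=CH–COCH3)
Conditions: (MeO)2P(O)CH2COCH3, NaH, THF, 0 to 50 °C
Reagents that add atoms: dimethyl (2-oxopropyl)phosphonate COP(=O)(CC(C)=O)OC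
Why: Horner–Wadsworth–Emmons olefination of the non-enolisable aldehyde gives the E enone whose alkene carbons are C8 and C7.

Step 19
Reactants: 25 enone
Product: 26 (R)-allylic alcohol
Conditions: (S)-2-methyl-CBS-oxazaborolidine (0.2 equiv), BH3·SMe2, THF, −20 °C
Reagents that add atoms: none
Why: Corey–Bakshi–Shibata reduction with the (S)-catalyst should give the (R)-carbinol by reagent control (alkenyl as the large group); this centre later dictates C8.

## Ring A acid (steps 20–24)

Step 20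
Reactants: 27 4-bromo-2-methoxy-6-methylphenol
Product: 28 (4-bromo-2-methoxy-6-methylphenoxy)(tert-butyl)dimethylsilane
Conditions: TBSCl, imidazole, DMF, rt
Reagents that add atoms: tert-butyldimethylsilyl chloride CC(C)(C)[Si](C)(C)Cl
Why: Silylation protects the phenol (future O3) until it is needed for quinone formation.

Step 21
Reactants: 28 aryl bromide
Product: 29 tert-butyl 2-[4-(tert-butyldimethylsilyloxy)-3-methoxy-5-methylphenyl]propanoate
Conditions: tert-butyl propanoate, LiNCy2, Pd(dba)2 (cat.), P(t-Bu)3 (cat.), PhMe, rt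
Reagents that add atoms: tert-butyl propanoate CCC(=O)OC(C)(C)C
Why: Palladium-catalysed α-arylation of the ester enolate attaches C9 (with Me25) to C10.

Step 22
Reactants: 29 aryl propanoate
Product: 30 tert-butyl 2-[2-bromo-4-(tert-butyldimethylsilyloxy)-5-methoxy-3-methylphenyl]propanoate
Conditions: NBS, MeCN, 0 °C
Reagents that add atoms: N-bromosuccinimide O=C1CCC(=O)N1Br
Why: Electrophilic bromination should occur para to the methoxy group (C5), the position activated by the strongest free donor, in preference to C1, which lies between the methoxy group and the side chain.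

Step 23
Reactants: 30 bromo ester
Product: 31 2-[2-bromo-4-(tert-butyldimethylsilyloxy)-5-methoxy-3-methylphenyl]propanoic acid
Conditions: CF3CO2H, CH2Cl2, 0 °C
Reagents that add atoms: none
Why: Acidolysis of the tert-butyl ester (loss of isobutene) frees the acid while the aryl silyl ether survives.

Step 24
Reactants: 31 bromo acid
Product: 32 2-[4-(tert-butyldimethylsilyloxy)-2-ethenyl-5-methoxy-3-methylphenyl]propanoic acid
Conditions: Bu3SnCH=CH2, Pd2(dba)3 (cat.), P(t-Bu)3 (cat.), dioxane, 90 °C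
Reagents that add atoms: tributyl(vinyl)stannane C=C[Sn](CCCC)(CCCC)CCCC
Why: Stille coupling installs the vinyl group whose inner carbon becomes C6.

## Union, ring B, dioxane, ring C (steps 25–33)

Step 25
Reactants: 26 (R)-allylic alcohol; 32 aryl propanoic acid
Product: 33 allylic 2-arylpropanoate ester
Conditions: DCC, DMAP (cat.), CH2Cl2, 0 °C to rt
Reagents that add atoms: none
Why: Steglich esterification joins the two halves; the α-centre of the acid is irrelevant because it is enolised next.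

Step 26
Reactants: 33 allylic ester
Product: 36 Claisen acid with C8–C9 bond, via silyl ketene acetal 34 (not isolated), via silyl ester 35 (not isolated)
Conditions: LiN(i-Pr)2, TMSCl, Et3N, THF, −78 to 40 °C; then aq. citric acid
Reagents that add atoms: none
Why: Ireland–Claisen rearrangement: kinetic enolisation in THF should place the aryl group syn to the allyloxy oxygen, and the chair transition state with the carbinol methyl equatorial transfers the (R)-carbinol chirality through the E alkene to C8 (H α) and sets C9 (Me25 β, CO2H α) relative to it.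

Step 27
Reactants: 36 Claisen acid
Product: 37 1,2-dihydronaphthalene acid (ring B closed, C6=C7)
Conditions: second-generation Grubbs catalyst (H2IMes)(PCy3)Cl2Ru=CHPh (cat.), PhMe, 60 °C
Reagents that add atoms: none
Why: Ring-closing metathesis between the aryl vinyl group and the propenyl group closes ring B as the C6=C7 styrene with loss of propene and no change at C8 or C9.

Step 28
Reactants: 37 ring B acid
Product: 39 diazoketone, via acid chloride 38 (not isolated)
Conditions: 1-chloro-N,N,2-trimethylprop-1-en-1-amine, CH2Cl2, 0 °C; then CH2N2, Et2O, 0 °C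
Reagents that add atoms: diazomethane C=[N+]=[N-]
Why: Neutral acid chloride formation and acylation of diazomethane (first stage of the Arndt–Eistert homologation) should tolerate the acetal and bring in the carbon that becomes C11.

Step 29
Reactants: 39 diazoketone
Product: 40 homologated acid (C9–CH2–CO2H)
Conditions: PhCO2Ag (cat.), Et3N, THF/H2O, 45 °C
Reagents that add atoms: water O
Why: Wolff rearrangement moves the quaternary C9 with retention onto the former diazo carbon, and hydration of the ketene gives the acid.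

Step 30
Reactants: 40 homologated acid
Product: 41 phenol aldehyde acid (free 3-OH, C13–CHO)
Conditions: 48% aq. HF, MeCN, 0 °C to rt
Reagents that add atoms: water O
Why: Aqueous HF should both cleave the aryl silyl ether and hydrolyse the dimethyl acetal, so no acid treatment is needed after the sesquiterpene is attached.

Step 31
Reactants: 41 phenol aldehyde acid; 9 guaia-1(5),3,11-triene
Product: 43 dioxane adduct (11,12-seco compound), via o-quinone 42 (not isolated)
Conditions: 2-iodoxybenzoic acid (IBX), DMF, rt; then 9 (3 equiv), CH2Cl2, −20 °C to rt; chromatography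
Reagents that add atoms: 2-iodoxybenzoic acid O=C1OI(=O)(O)c2ccccc12
Why: Oxidative demethylation of the 2-methoxyphenol gives the o-quinone, whose inverse-demand hetero-Diels–Alder addition to the tetrasubstituted C1′=C5′ bond is suprafacial (cis dioxane fusion) and should join O3 to the diene terminus C1′; approach to the face bearing the C7′ and C10′ substituents, which leads to the target, is not enforced, so the facial isomer must be separated.

Step 32
Reactants: 43 dioxane adduct
Product: 44 N-aziridinylimine of the C12 aldehyde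
Conditions: 1-amino-2-phenylaziridine, CH2Cl2, 0 °C
Reagents that add atoms: 1-amino-2-phenylaziridine NN1CC1c1ccccc1
Why: Hydrazone-type condensation converts the non-enolisable aldehyde into the radical acceptor.

Step 33
Reactants: 44 N-aziridinylimine acid
Product: 46 target CNP0113384.1, via thiohydroxamate ester 45 (not isolated)
Conditions: N-hydroxypyridine-2-thione, DCC, DMAP (cat.), CH2Cl2, dark, 0 °C; then (Me3Si)3SiH (syringe pump), hν (tungsten lamp), PhH, 15 °C, 0.005 M
Reagents that add atoms: none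
Why: The silyl radical strips the thiohydroxamate, CO2 is lost and the primary C11 radical adds to C12 of the C=N bond; the aminyl radical opens the aziridine, styrene and N2 depart, and the C12 radical takes hydrogen from (Me3Si)3SiH, which carries the chain. The closest known reaction type is the tin- or silane-mediated radical cyclisation onto aldehyde N-aziridinylimines, where the imine carbon is first radical acceptor and then radical donor, here fed by a standard decarboxylative radical source. Ring C closes in the 6-exo-trig mode across the two arms held gauche on the C8–C14 bond. No stereocentre is formed: C11 and C12 end as methylenes, and C8, C9, C13 and C14 are already set in steps 15, 17 and 26, so the B/C and C/D trans fusions cannot be lost. The step needs cyclisation to outrun hydrogen transfer to C11 and the 1,2-aryl (neophyl-type) shift; slow silane addition, low temperature and the fast addition to C=N should secure this, and C11 has no alkene within 5-exo reach.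

## Compound list

1 | (S)-carvone | C=C(C)[C@H]1CC=C(C)C(=O)C1 | starting material
2 | (2R,5S)-2-methyl-5-(prop-1-en-2-yl)cyclohexan-1-one | C=C(C)[C@H]1CC[C@@H](C)C(=O)C1 | intermediate
3 | ethyl (3R,6S)-3-methyl-2-oxo-6-(prop-1-en-2-yl)cycloheptane-1-carboxylate (C1 epimers) | C=C(C)[C@H]1CC[C@@H](C)C(=O)C(C(=O)OCC)C1 | intermediate
4 | ethyl (3R,6S)-3-methyl-6-(prop-1-en-2-yl)-2-(trifluoromethylsulfonyloxy)cyclohept-1-ene-1-carboxylate | C=C(C)[C@H]1CC[C@@H](C)C(OS(=O)(=O)C(F)(F)F)=C(C(=O)OCC)C1 | intermediate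
5 | ethyl (3R,6S)-3-methyl-6-(prop-1-en-2-yl)cyclohept-1-ene-1-carboxylate | C=C(C)[C@H]1CC[C@@H](C)C=C(C(=O)OCC)C1 | intermediate
6 | 1-[(3R,6S)-3-methyl-6-(prop-1-en-2-yl)cyclohept-1-en-1-yl]-2-(trimethylsilyl)ethan-1-one | C=C(C)[C@H]1CC[C@@H](C)C=C(C(=O)C[Si](C)(C)C)C1 | intermediate
7 | 1-[(3R,6S)-3-methyl-6-(prop-1-en-2-yl)cyclohept-1-en-1-yl]ethan-1-one | C=C(C)[C@H]1CC[C@@H](C)C=C(C(C)=O)C1 | intermediate
8 | 2-[(3R,6S)-3-methyl-6-(prop-1-en-2-yl)cyclohept-1-en-1-yl]but-3-en-2-ol (carbinol epimers) | C=C(C)[C@H]1CC[C@@H](C)C=C(C(C)(O)C=C)C1 | intermediate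
9 | (5S,8R)-3,8-dimethyl-5-(prop-1-en-2-yl)-1,4,5,6,7,8-hexahydroazulene | C=C(C)[C@H]1CC[C@@H](C)C2=C(C1)C(C)=CC2 | intermediate
10 | 3-methylcyclohex-2-en-1-one | CC1=CC(=O)CCC1 | starting material
11 | (R)-3-methyl-3-phenylcyclohexan-1-one | O=C1CCC[C@@](C)(c2ccccc2)C1 | intermediate
12 | (1R)-1-methyl-3-oxocyclohexane-1-carboxylic acid | O=C(O)[C@]1(C)CCCC(=O)C1 | intermediate
13 | methyl (1R)-1-methyl-3-oxocyclohexane-1-carboxylate | COC(=O)[C@]1(C)CCCC(=O)C1 | intermediate
14 | methyl (1R)-1,4-dimethyl-3-oxocyclohexane-1-carboxylate (C4 epimers) | COC(=O)[C@]1(C)CCC(C)C(=O)C1 | intermediate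
15 | (S)-1-phenylethyl imine of 14 | COC(=O)[C@]1(C)CCC(C)C(=N[C@@H](C)c2ccccc2)C1 | intermediate
16 | C17-alkylated imine | COC(=O)[C@]1(C)CC[C@](C)(CCC(=O)CC)C(=N[C@@H](C)c2ccccc2)C1 | intermediate
17 | methyl (1R,4R)-1,4-dimethyl-3-oxo-4-(3-oxopentyl)cyclohexane-1-carboxylate | CCC(=O)CC[C@@]1(C)CC[C@@](C)(C(=O)OC)CC1=O | intermediate
18 | methyl (2R,4aR)-2,4a,8-trimethyl-7-oxo-1,2,3,4,4a,5,6,7-octahydronaphthalene-2-carboxylate | CC1=C2C[C@](C)(C(=O)OC)CC[C@]2(C)CCC1=O | intermediate
19 | methyl (2R,4aR,8aS)-2,4a,8-trimethyl-7-oxodecahydronaphthalene-2-carboxylate (cis-fused, C8 epimers) | CC1[C@@H]2C[C@](C)(C(=O)OC)CC[C@]2(C)CCC1=O | intermediate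
20 | trimethylsilyl enol ether of 19 (C13=C14) | CC1=C(O[Si](C)(C)C)CC[C@@]2(C)CC[C@@](C)(C(=O)OC)C[C@@H]12 | intermediate
21 | D/E keto acetal: 13α-methyl, 13β-dimethoxymethyl, 14-oxo | C[C@]1(C(OC)OC)[C@@H]2C[C@](C)(C(=O)OC)CC[C@]2(C)CCC1=O | intermediate
22 | 14-(methoxymethylidene) enol ether of 21 | C[C@]1(C(OC)OC)[C@@H]2C[C@](C)(C(=O)OC)CC[C@]2(C)CCC1=COC | intermediate
23 | 14-carbaldehyde (C14 epimers) | C[C@]1(C(OC)OC)[C@@H]2C[C@](C)(C(=O)OC)CC[C@]2(C)CCC1C=O | intermediate
24 | 14β-methyl-14α-carbaldehyde | C[C@]1(C(OC)OC)[C@@H]2C[C@](C)(C(=O)OC)CC[C@]2(C)CC[C@]1(C)C=O | intermediate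
25 | (E)-enone C14–CH=CH–COCH3 | CC(=O)/C=C/[C@@]1(C)CC[C@@]2(C)CC[C@@](C)(C(=O)OC)C[C@H]2[C@]1(C)C(OC)OC | intermediate
26 | (R,E)-allylic alcohol | C[C@@H](O)/C=C/[C@@]1(C)CC[C@@]2(C)CC[C@@](C)(C(=O)OC)C[C@H]2[C@]1(C)C(OC)OC | intermediate
27 | 4-bromo-2-methoxy-6-methylphenol | COc1cc(Br)cc(C)c1O | starting material
28 | (4-bromo-2-methoxy-6-methylphenoxy)(tert-butyl)dimethylsilane | COc1cc(Br)cc(C)c1O[Si](C)(C)C(C)(C)C | intermediate
29 | tert-butyl 2-[4-(tert-butyldimethylsilyloxy)-3-methoxy-5-methylphenyl]propanoate | CC(C(=O)OC(C)(C)C)c1cc(C)c(O[Si](C)(C)C(C)(C)C)c(OC)c1 | intermediate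
30 | tert-butyl 2-[2-bromo-4-(tert-butyldimethylsilyloxy)-5-methoxy-3-methylphenyl]propanoate | CC(C(=O)OC(C)(C)C)c1cc(OC)c(O[Si](C)(C)C(C)(C)C)c(C)c1Br | intermediate
31 | 2-[2-bromo-4-(tert-butyldimethylsilyloxy)-5-methoxy-3-methylphenyl]propanoic acid | CC(C(=O)O)c1cc(OC)c(O[Si](C)(C)C(C)(C)C)c(C)c1Br | intermediate
32 | 2-[4-(tert-butyldimethylsilyloxy)-2-ethenyl-5-methoxy-3-methylphenyl]propanoic acid | CC(C(=O)O)c1cc(OC)c(O[Si](C)(C)C(C)(C)C)c(C)c1C=C | intermediate
33 | allylic ester of 26 with 32 | COc1cc(c(C=C)c(C)c1O[Si](C)(C)C(C)(C)C)C(C)C(=O)O[C@H](C)/C=C/[C@@]2(C)CC[C@@]3(C)CC[C@@](C)(C(=O)OC)C[C@H]3[C@]2(C)C(OC)OC | intermediate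
34 | trimethylsilyl ketene acetal of 33 (aryl syn to allyloxy) | COc1cc(c(C=C)c(C)c1O[Si](C)(C)C(C)(C)C)/C(C)=C(/O[Si](C)(C)C)O[C@H](C)/C=C/[C@@]2(C)CC[C@@]3(C)CC[C@@](C)(C(=O)OC)C[C@H]3[C@]2(C)C(OC)OC | intermediate
35 | trimethylsilyl ester of 36 | COc1cc(c(C=C)c(C)c1O[Si](C)(C)C(C)(C)C)[C@](C)(C(=O)O[Si](C)(C)C)[C@H](/C=C/C)[C@@]2(C)CC[C@@]3(C)CC[C@@](C)(C(=O)OC)C[C@H]3[C@]2(C)C(OC)OC | intermediate
36 | Claisen acid (C9 quaternary, C8 propenyl) | COc1cc(c(C=C)c(C)c1O[Si](C)(C)C(C)(C)C)[C@](C)(C(=O)O)[C@H](/C=C/C)[C@@]2(C)CC[C@@]3(C)CC[C@@](C)(C(=O)OC)C[C@H]3[C@]2(C)C(OC)OC | intermediate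
37 | ring B acid (C9–CO2H) | COc1cc2c(c(C)c1O[Si](C)(C)C(C)(C)C)C=C[C@H]([C@@]3(C)CC[C@@]4(C)CC[C@@](C)(C(=O)OC)C[C@H]4[C@]3(C)C(OC)OC)[C@@]2(C)C(=O)O | intermediate
38 | acid chloride of 37 | COc1cc2c(c(C)c1O[Si](C)(C)C(C)(C)C)C=C[C@H]([C@@]3(C)CC[C@@]4(C)CC[C@@](C)(C(=O)OC)C[C@H]4[C@]3(C)C(OC)OC)[C@@]2(C)C(Cl)=O | intermediate
39 | diazoketone | COc1cc2c(c(C)c1O[Si](C)(C)C(C)(C)C)C=C[C@H]([C@@]3(C)CC[C@@]4(C)CC[C@@](C)(C(=O)OC)C[C@H]4[C@]3(C)C(OC)OC)[C@@]2(C)C(=O)C=[N+]=[N-] | intermediate
40 | homologated acid (C9–CH2–CO2H) | COc1cc2c(c(C)c1O[Si](C)(C)C(C)(C)C)C=C[C@H]([C@@]3(C)CC[C@@]4(C)CC[C@@](C)(C(=O)OC)C[C@H]4[C@]3(C)C(OC)OC)[C@@]2(C)CC(=O)O | intermediate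
41 | phenol aldehyde acid | COc1cc2c(c(C)c1O)C=C[C@H]([C@@]3(C)CC[C@@]4(C)CC[C@@](C)(C(=O)OC)C[C@H]4[C@]3(C)C=O)[C@@]2(C)CC(=O)O | intermediate
42 | 2,3-o-quinone of 41 | O=C1C=C2C(=C(C)C1=O)C=C[C@H]([C@@]3(C)CC[C@@]4(C)CC[C@@](C)(C(=O)OC)C[C@H]4[C@]3(C)C=O)[C@@]2(C)CC(=O)O | intermediate
43 | dioxane adduct (11,12-seco acid aldehyde) | C=C(C)[C@H]1CC[C@@H](C)[C@]23CC=C(C)[C@@]2(C1)Oc1cc2c(c(C)c1O3)C=C[C@H]([C@@]4(C)CC[C@@]5(C)CC[C@@](C)(C(=O)OC)C[C@H]5[C@]4(C)C=O)[C@@]2(C)CC(=O)O | intermediate
44 | N-(2-phenylaziridin-1-yl)imine of 43 | C=C(C)[C@H]1CC[C@@H](C)[C@]23CC=C(C)[C@@]2(C1)Oc1cc2c(c(C)c1O3)C=C[C@H]([C@@]4(C)CC[C@@]5(C)CC[C@@](C)(C(=O)OC)C[C@H]5[C@]4(C)C=NN6CC6c7ccccc7)[C@@]2(C)CC(=O)O | intermediate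
45 | O-acyl thiohydroxamate of 44 | C=C(C)[C@H]1CC[C@@H](C)[C@]23CC=C(C)[C@@]2(C1)Oc1cc2c(c(C)c1O3)C=C[C@H]([C@@]4(C)CC[C@@]5(C)CC[C@@](C)(C(=O)OC)C[C@H]5[C@]4(C)C=NN6CC6c7ccccc7)[C@@]2(C)CC(=O)ON8C=CC=CC8=S | intermediate
46 | CNP0113384.1 | C=C(C)[C@H]1CC[C@@H](C)[C@]23CC=C(C)[C@@]2(C1)Oc1cc2c(c(C)c1O3)C=C[C@H]1[C@@]2(C)CC[C@@]2(C)[C@@H]3C[C@](C)(C(=O)OC)CC[C@]3(C)CC[C@]12C | target

## Step count and risks

Total step count: 33. Longest linear sequence: 21 steps (steps 8–19, then 25–33, from 3-methylcyclohex-2-en-1-one).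

**Step 31.** The quinone may approach the diene face anti to the pseudo-axial C10′ methyl (the sterically easier face), the diene may scramble by 1,5-hydrogen shifts, and the vinylogous o-quinone may tautomerise to the quinone methide before it is trapped. The fallback uses a hydroxyl group on the face that leads to the target to steer the quinone by hydrogen bonding and sets out from 7 and 42. Hydration of the isopropenyl group of 7 (Co(acac)2, PhSiH3, O2) gives the hydroxy ketone F1; vinylmagnesium bromide gives the diol F2; brief acid treatment as in step 7 gives the dienol F3. Cycloaddition of F3 with 42 gives the hydroxy adduct F4. Condensation as in step 32 gives the hydroxy N-aziridinylimine F5, and the radical closure of step 33 through the thiohydroxamate ester F6 gives the 11′-hydroxy compound F7. Dehydration of F7 with methyl N-(triethylammoniumsulfonyl)carbamate (Burgess reagent) comes back to the route at 46.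

**Step 17.** Methyl iodide may attack the aldehyde enolate on the wrong face (poor facial selectivity next to the C13 quaternary centre) or on oxygen. The fallback delivers the methyl carbon by cyclopropanation instead of enolate alkylation and sets out from 21: the enol ether 22 is isolated, Simmons–Smith cyclopropanation (Et2Zn, CH2I2) gives the methoxycyclopropane F8, and buffered aqueous acid opens it to the α-methyl aldehyde, coming back at 24.

**Step 33.** The C11 radical may be reduced or undergo a 1,2-aryl shift before the two arms reach each other (slow rotation about the crowded C8–C14 bond). The fallback closes ring C by an organosamarium addition and sets out from 43. Decarboxylative iodination (PhI(OAc)2, I2, hν) gives the neopentyl iodide F9. SmI2 with HMPA in THF closes ring C in a Barbier-type addition to the C12 aldehyde, giving the 12-hydroxy compound F10. The phenyl thionocarbonate F11 (PhOC(S)Cl, pyridine) is then reduced by Barton–McCombie deoxygenation (Bu3SnH, AIBN), coming back at 46.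

Further compounds
F1 | step 31 | 1-[(3R,6S)-6-(2-hydroxypropan-2-yl)-3-methylcyclohept-1-en-1-yl]ethan-1-one | CC(C)(O)[C@H]1CC[C@@H](C)C=C(C(C)=O)C1
F2 | step 31 | 2-[(3R,6S)-6-(2-hydroxypropan-2-yl)-3-methylcyclohept-1-en-1-yl]but-3-en-2-ol | CC(C)(O)[C@H]1CC[C@@H](C)C=C(C(C)(O)C=C)C1
F3 | step 31 | 2-[(5S,8R)-3,8-dimethyl-1,4,5,6,7,8-hexahydroazulen-5-yl]propan-2-ol | CC(C)(O)[C@H]1CC[C@@H](C)C2=C(C1)C(C)=CC2
F4 | step 31 | 11′-hydroxy analogue of adduct 43 | CC(C)(O)[C@H]1CC[C@@H](C)[C@]23CC=C(C)[C@@]2(C1)Oc1cc2c(c(C)c1O3)C=C[C@H]([C@@]4(C)CC[C@@]5(C)CC[C@@](C)(C(=O)OC)C[C@H]5[C@]4(C)C=O)[C@@]2(C)CC(=O)O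
F5 | step 31 | 11′-hydroxy analogue of N-aziridinylimine 44 | CC(C)(O)[C@H]1CC[C@@H](C)[C@]23CC=C(C)[C@@]2(C1)Oc1cc2c(c(C)c1O3)C=C[C@H]([C@@]4(C)CC[C@@]5(C)CC[C@@](C)(C(=O)OC)C[C@H]5[C@]4(C)C=NN6CC6c7ccccc7)[C@@]2(C)CC(=O)O
F6 | step 31 | 11′-hydroxy analogue of thiohydroxamate ester 45 | CC(C)(O)[C@H]1CC[C@@H](C)[C@]23CC=C(C)[C@@]2(C1)Oc1cc2c(c(C)c1O3)C=C[C@H]([C@@]4(C)CC[C@@]5(C)CC[C@@](C)(C(=O)OC)C[C@H]5[C@]4(C)C=NN6CC6c7ccccc7)[C@@]2(C)CC(=O)ON8C=CC=CC8=S
F7 | step 31 | 11′-hydroxy-11′,12′-dihydro analogue of 46 | CC(C)(O)[C@H]1CC[C@@H](C)[C@]23CC=C(C)[C@@]2(C1)Oc1cc2c(c(C)c1O3)C=C[C@H]1[C@@]2(C)CC[C@@]2(C)[C@@H]3C[C@](C)(C(=O)OC)CC[C@]3(C)CC[C@]12C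
F8 | step 17 | spiro methoxycyclopropane from enol ether 22 | C[C@]1(C(OC)OC)[C@@H]2C[C@](C)(C(=O)OC)CC[C@]2(C)CC[C@@]13CC3OC
F9 | step 33 | C9-iodomethyl C13-aldehyde seco adduct | C=C(C)[C@H]1CC[C@@H](C)[C@]23CC=C(C)[C@@]2(C1)Oc1cc2c(c(C)c1O3)C=C[C@H]([C@@]4(C)CC[C@@]5(C)CC[C@@](C)(C(=O)OC)C[C@H]5[C@]4(C)C=O)[C@@]2(C)CI
F10 | step 33 | 12-hydroxy analogue of 46 | C=C(C)[C@H]1CC[C@@H](C)[C@]23CC=C(C)[C@@]2(C1)Oc1cc2c(c(C)c1O3)C=C[C@H]1[C@@]2(C)CC(O)[C@@]2(C)[C@@H]3C[C@](C)(C(=O)OC)CC[C@]3(C)CC[C@]12C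
F11 | step 33 | 12-O-phenoxythiocarbonyl derivative of F10 | C=C(C)[C@H]1CC[C@@H](C)[C@]23CC=C(C)[C@@]2(C1)Oc1cc2c(c(C)c1O3)C=C[C@H]1[C@@]2(C)CC(OC(=S)Oc4ccccc4)[C@@]2(C)[C@@H]3C[C@](C)(C(=O)OC)CC[C@]3(C)CC[C@]12C
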